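## Structural features

Marchantin H is a macrocyclic bis(bibenzyl). Four benzene rings are held in one 18-membered ring by two diaryl ether oxygens (ring A–O–ring B and ring C–O–ring D) and two CH2CH2 bridges (ring B–ring C and ring D–ring A). Ring A is a phenol with the ether oxygen ortho and the bridge para to its hydroxyl; ring B is a para-phenylene; ring C is a 1,2,3,4-tetrasubstituted catechol whose ether oxygen lies between a hydroxyl and the bridge carbon; ring D is a meta-phenylene. The target has no stereocentre and no alkene, so the only spatial issue is the strain of a cyclophane that contains a para-bridged ring. The free catechol of ring C is prone to oxidation, and all three hydroxyls would interfere with base, hydride and halogenating reagents, so they are carried as methyl ethers until the last step. The real difficulties are the ether at the doubly ortho-substituted carbon of ring C and the closure of the 18-membered ring. The key step exploits the fact that both carbons of the ring B–ring C bridge are benzylic. A sulfur atom placed between them gives a 19-membered ring that closes easily by S-alkylation. After oxidation both flanking CH2 groups are acidic, and loss of SO2 contracts the ring to the 18-membered carbon skeleton.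

## Logic of the disconnections

23 ⇒ 22. The three phenolic O–H bonds are replaced by O–CH3 bonds. This masks the catechol and the ring A phenol through every basic, reductive and oxidative step. The forward step must cleave three alkyl–oxygen bonds and spare both diaryl ether bonds; BBr3 attacks only the methyl carbons.

22 ⇒ 21. A C=C bond is introduced between the two carbons of the ring B–ring C bridge. This turns a bond between two sp3 carbons into one that an olefin-forming reaction can make. The forward step is a plain hydrogenation, and either alkene geometry serves.

21 ⇒ 18 (key disconnection). The benzylic C=C bond is cut and an SO2 unit is inserted between its two carbons, which enlarges the ring from 18 to 19 members. The gain is that a strained ring no longer has to be closed by C–C bond formation. The forward step must halogenate one sulfone α-carbon and close the three-membered ring from the other, and nothing else in 18 may be base-sensitive.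

18 ⇒ 16 ⇒ 15. The two S=O bonds are removed, then both benzylic C–S bonds are cut, leaving an acyclic bis-electrophile 15 and a sulfide dianion. The macrocyclisation becomes a thiolate SN2 reaction at an unhindered benzylic carbon, the most dependable ring closure available here. It demands pseudo-high dilution and a medium in which the electron-rich benzylic bromide does not solvolyse.

15 ⇒ 14 ⇒ 13. Both C–Br bonds go back to C–OH, and one CH2OH (on ring B) goes back to a methyl ester. The ester is the group that activated ring B for ether formation, so it costs no extra step. It also keeps the ring B carbon inert while the other bridge is built.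

13 ⇒ 12 ⇒ 5 + 10. The ring A–ring D bridge is desaturated and its C=C bond cut by a Wittig disconnection into 5 and 10. This divides the molecule into two diaryl ethers of similar size. The olefination must tolerate a free benzylic alcohol and an ester, and the hydrogenation must not cleave the benzylic C–O bond.

5 ⇒ 4 ⇒ 3 ⇒ 1 + 2. The C–P bond and the benzylic C–O bond go back to the aldehyde of 3. The ring B carbon–oxygen bond of the ring A–O–ring B ether is then cut. Ring B carries the leaving group because its para ester activates addition–elimination, which leaves two commercial benzenes and no metal.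

10 ⇒ 8 ⇒ 6 + 7. The ring D aldehyde is masked again as its acetal and the ring C alcohol is returned to the aldehyde. The ring D carbon–oxygen bond of the ring C–O–ring D ether is then cut. The hindered ring C oxygen is the nucleophile and the unhindered ring D carbon the electrophile, which requires a copper-mediated coupling. The acetal of 7 keeps the two carbonyl carbons distinct.

## Other disconnections considered

Alternative 1: The cut runs through ring D itself: two ring C–C bonds are broken so that ring D is built from a pyrone. The precursor would be the 4-aryloxy-6-arylethyl-2-pyrone A1. Heated with the dienophile A2 and a base, it should add across C3 and C6 of the pyrone, lose the lactone bridge as CO2 and eliminate the sulfinate, giving the ring C–O–ring D aldehyde A3.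
- In its favour: the hindered ring C oxygen would be attached by addition–elimination at C4 of a pyrone, a vinylogous acyl substitution that needs no copper. On this point it is better than the Ullmann coupling of the chosen plan. The meta relation on ring D is fixed by the pyrone positions and cannot go wrong.
- Against it: ring D is a plain meta-disubstituted benzene that can be bought, so building it costs the steps needed to assemble A1. The cycloaddition needs prolonged heating with an aldehyde present. A3 is still acyclic: ring B must be attached at the ring A bromide and the macrocycle closed by a further reaction.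
- Comparison: structurally it addresses the hindered ether and leaves the ring closure unanswered, whereas the chosen plan addresses the ring closure. Mechanistically it is a pericyclic cascade, against the ionic sequence of the chosen plan. In step count it is expected to be the longer route.

Alternative 2: The cut is the aryl C–O bond between the ring B oxygen and C3 of ring A, made as the ring-closing bond. The seco bisphenol A4 (ring A as a 2,6-dibromophenol, ring B as a 2,6-dichlorophenol) would be oxidised with Tl(NO3)3 in methanol and then reduced with Zn in acetic acid, giving the trihalogenated macrocycle A5.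
- In its favour: ether formation and macrocyclisation occur in one operation, near room temperature and without base. No activating group is needed on ring B, and the ring A hydroxyl is already free in A5. On these points it equals or betters the chosen plan.
- Against it: four halogens must be installed and three removed afterwards. Trivalent thallium is used stoichiometrically and is highly toxic. The dimethoxy-substituted ring C is itself oxidisable, so chemoselectivity is uncertain. A4 must already contain the hindered ring C–O–ring D ether and both bridges, so the sequence is long and linear.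
- Comparison: the chosen plan closes the ring at an unhindered benzylic carbon with a thiolate, and that is more predictable than an oxidative coupling through a para-bridged ring. In step count the halogenation and dehalogenation roughly cancel the steps saved, and ring C still needs BBr3.

Alternative 3: The cut is the aryl C–O bond between the ring D oxygen and the ring C carbon, again as the ring-closing bond. The seco fluoro ketone A6 would be treated with Cs2CO3 in DMF at high dilution. The ring D phenoxide displaces the fluoride ortho to the ketone and gives the macrocyclic ketone A7.
- In its favour: the most hindered bond and the 18-membered ring are made together, and the plan is convergent. It needs no copper coupling, no sulfur and no halocarbon. The ring closure takes one step against three in the chosen plan (sulfide formation, oxidation, contraction), so on convergency and on the step count of the closure it is the better plan.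
- Against it: the fluoride sits between the acyl carbon and a methoxy group on an electron-rich ring, and its only activator is a ketone weakened by the para methoxy group. The substitution is therefore slow at the dilution a macrocyclisation needs. The CH2 between carbonyl and ring B is about as acidic as the phenol, so enolate side reactions (self-condensation, oxidation, intermolecular arylation) compete. The ketone must afterwards be removed, which returns one or two steps.
- Comparison: overall the step count is similar or slightly lower. The chosen plan trades this for a ring closure that does not depend on a marginal aromatic substitution. It makes the hindered ether early and intermolecularly, where heat and excess reagent can be applied.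

Key step: step 12

Assumption: 21 is drawn as the E alkene and 12 is carried as an E/Z mixture; either geometry serves in both cases because the next step saturates the bond.

## Route

Step 1
Reactants: 1 isovanillin (3-hydroxy-4-methoxybenzaldehyde); 2 methyl 4-fluorobenzoate
Product: 3 methyl 4-(5-formyl-2-methoxyphenoxy)benzoate
Conditions: K2CO3, dry DMSO, 120 °C, N2
Reagents that add atoms: none
Why: Nucleophilic aromatic substitution (addition–elimination): the phenoxide of 1 attacks the carbon para to the ester of 2 and fluoride leaves. An ester rather than an aldehyde is used as the activator so that the two carbonyl carbons of 3 stay distinguishable.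

Step 2
Reactants: 3 methyl 4-(5-formyl-2-methoxyphenoxy)benzoate
Product: 4 methyl 4-[5-(hydroxymethyl)-2-methoxyphenoxy]benzoate
Conditions: NaBH4, MeOH–THF, 0 °C
Reagents that add atoms: none
Why: Chemoselective hydride reduction: NaBH4 reduces the aryl aldehyde and leaves the methyl benzoate untouched at 0 °C.

Step 3
Reactants: 4 methyl 4-[5-(hydroxymethyl)-2-methoxyphenoxy]benzoate
Product: 5 {4-methoxy-3-[4-(methoxycarbonyl)phenoxy]benzyl}triphenylphosphonium bromide
Conditions: Ph3P·HBr, MeCN, reflux
Reagents that add atoms: triphenylphosphine hydrobromide, Br.P(c1ccccc1)(c1ccccc1)c1ccccc1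
Why: Acid-promoted substitution of a benzylic alcohol by a phosphine: the para-methoxybenzylic C–O bond ionises readily under HBr and PPh3 captures the carbon. The phosphonium salt forms in one operation, without a separate benzylic bromide.

Step 4
Reactants: 6 2-hydroxy-3,4-dimethoxybenzaldehyde; 7 2-(3-bromophenyl)-1,3-dioxolane
Product: 8 2-[3-(1,3-dioxolan-2-yl)phenoxy]-3,4-dimethoxybenzaldehyde
Conditions: CuO (0.3 equiv), K2CO3, pyridine, reflux, N2
Reagents that add atoms: none
Why: Ullmann diaryl ether synthesis: copper-mediated coupling of the potassium phenoxide of 6 with the unactivated aryl bromide 7, under forcing classical conditions because the phenoxide is flanked on both sides. The dioxolane is inert to base and keeps the ring D carbonyl distinct from the ring C aldehyde.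

Step 5
Reactants: 8 2-[3-(1,3-dioxolan-2-yl)phenoxy]-3,4-dimethoxybenzaldehyde
Product: 10 3-[6-(hydroxymethyl)-2,3-dimethoxyphenoxy]benzaldehyde, via acetal alcohol 9 (not isolated)
Conditions: NaBH4, THF–H2O, 0 °C; then 2 M HCl to pH 1, rt
Reagents that add atoms: water, O
Why: Hydride reduction of the ring C aldehyde, then acid-catalysed acetal hydrolysis in the same flask; the acid destroys remaining hydride before the ring D aldehyde is released. Alcohol-free aqueous THF avoids etherification of the electron-rich benzylic alcohol.

Step 6
Reactants: 5 {4-methoxy-3-[4-(methoxycarbonyl)phenoxy]benzyl}triphenylphosphonium bromide; 10 3-[6-(hydroxymethyl)-2,3-dimethoxyphenoxy]benzaldehyde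
Product: 12 methyl 4-[5-(2-{3-[6-(hydroxymethyl)-2,3-dimethoxyphenoxy]phenyl}ethenyl)-2-methoxyphenoxy]benzoate (E/Z mixture), via phosphonium ylide 11 (not isolated)
Conditions: K2CO3, 18-crown-6 (cat.), CH2Cl2, reflux
Reagents that add atoms: none
Why: Wittig olefination: solid carbonate with crown ether deprotonates the benzylic phosphonium salt but neither the alcohol nor the ester. The semi-stabilised ylide 11 should give both alkene isomers, which does not matter because the bond is saturated next.

Step 7
Reactants: 12 methyl 4-[5-(2-{3-[6-(hydroxymethyl)-2,3-dimethoxyphenoxy]phenyl}ethenyl)-2-methoxyphenoxy]benzoate (E/Z mixture)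
Product: 13 methyl 4-[5-(2-{3-[6-(hydroxymethyl)-2,3-dimethoxyphenoxy]phenyl}ethyl)-2-methoxyphenoxy]benzoate
Conditions: H2 (1 atm), 5% Pd/C, EtOAc, Et3N (1%), rt
Reagents that add atoms: none
Why: Heterogeneous catalytic hydrogenation of the stilbene; the neutral solvent and the trace of amine suppress hydrogenolysis of the electron-rich benzylic C–O bond.

Step 8
Reactants: 13 methyl 4-[5-(2-{3-[6-(hydroxymethyl)-2,3-dimethoxyphenoxy]phenyl}ethyl)-2-methoxyphenoxy]benzoate
Product: 14 {4-[5-(2-{3-[6-(hydroxymethyl)-2,3-dimethoxyphenoxy]phenyl}ethyl)-2-methoxyphenoxy]phenyl}methanol
Conditions: LiAlH4, THF, 0 °C → rt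
Reagents that add atoms: none
Why: Hydride reduction of the benzoate to the benzylic alcohol; aryl ethers are inert, and the free alcohol only consumes one hydride.

Step 9
Reactants: 14 {4-[5-(2-{3-[6-(hydroxymethyl)-2,3-dimethoxyphenoxy]phenyl}ethyl)-2-methoxyphenoxy]phenyl}methanol
Product: 15 1-(bromomethyl)-2-[3-(2-{3-[4-(bromomethyl)phenoxy]-4-methoxyphenyl}ethyl)phenoxy]-3,4-dimethoxybenzene
Conditions: PBr3, CH2Cl2, 0 °C; cold NaHCO3 work-up, used crude at once
Reagents that add atoms: phosphorus tribromide, BrP(Br)Br
Why: Substitution of both benzylic hydroxyls by bromide through phosphite activation. The bromide on ring C, para to a methoxy group, is solvolysis-prone, so the product is not chromatographed or stored.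

Step 10
Reactants: 15 1-(bromomethyl)-2-[3-(2-{3-[4-(bromomethyl)phenoxy]-4-methoxyphenyl}ethyl)phenoxy]-3,4-dimethoxybenzene
Product: 16 19-membered macrocyclic sulfide (tri-O-methyl; CH2–S–CH2 between ring B and ring C)
Conditions: Na2S·9H2O (1.05 equiv), degassed DMF; simultaneous syringe-pump addition of 15 (in THF) and of the sulfide (in DMF–H2O), about 2 mM final, rt, N2
Reagents that add atoms: sodium sulfide (as nonahydrate), [Na+].[Na+].[S-2]
Why: Double SN2 thioetherification: the first displacement is intermolecular and the second closes the 19-membered ring at an unhindered benzylic carbon, favoured over oligomerisation by pseudo-high dilution. The aprotic medium prevents solvolysis of the ring C benzylic bromide.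

Step 11
Reactants: 16 19-membered macrocyclic sulfide (tri-O-methyl)
Product: 18 19-membered macrocyclic dibenzylic sulfone (tri-O-methyl; CH2–SO2–CH2 between ring B and ring C), via macrocyclic sulfoxide 17 (not isolated)
Conditions: mCPBA (2.2 equiv), CH2Cl2, 0 °C → rt
Reagents that add atoms: 3-chloroperoxybenzoic acid, OOC(=O)c1cccc(Cl)c1
Why: Electrophilic oxidation at sulfur by the peracid, sulfide to sulfoxide 17 to sulfone 18. Sulfur is far more nucleophilic than the anisole-type rings, so two equivalents at low temperature should stop cleanly at the sulfone.

Step 12
Reactants: 18 19-membered macrocyclic dibenzylic sulfone (tri-O-methyl)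
Product: 21 18-membered macrocyclic E-stilbene (tri-O-methyl; CH=CH between ring B and ring C), via alpha-bromo sulfone 19 (not isolated), via episulfone 20 (not isolated)
Conditions: KOH/Al2O3, CBr2F2, t-BuOH–CH2Cl2, 0 °C → rt
Reagents that add atoms: none
Why: Ramberg–Bäcklund reaction with in situ halogenation; the closest known use is the conversion of dibenzylic sulfones and thia-cyclophane sulfones into stilbenes and cyclophane alkenes. KOH on alumina deprotonates one benzylic carbon next to sulfur (either one; the ring B side is drawn) and CBr2F2 transfers bromine to the carbanion, giving 19. Deprotonation of the other benzylic carbon and intramolecular displacement of bromide (3-exo-tet, a 1,3-elimination) gives the episulfone 20, which loses SO2 in a cheletropic step to leave 21. The 18-membered ring is therefore closed by C–C bond formation across the sulfur inside the existing 19-membered ring, not end to end, so no dilution is needed and the entropic cost was already paid in the C–S closure. No stereocentre persists: the centres of 19 and 20 are transient and racemic, and the alkene geometry (E expected from the trans episulfone under equilibrating base, Z acceptable) is erased in step 13. The step needs halogenation only at the sulfone α-carbons, and the substrate secures this because only those two CH2 groups are activated by both sulfonyl and aryl; the other bridge, the diaryl ethers and the methyl ethers are inert to KOH. CBr2F2 is preferred to CCl4 because the difluorocarbene it releases should not add to the stilbene.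

Step 13
Reactants: 21 18-membered macrocyclic E-stilbene (tri-O-methyl)
Product: 22 tri-O-methylmarchantin H
Conditions: H2 (1 atm), 10% Pd/C, EtOAc–EtOH, rt
Reagents that add atoms: none
Why: Catalytic hydrogenation of the cyclic stilbene to the bibenzyl bridge; no benzylic heteroatom remains that could be lost.

Step 14
Reactants: 22 tri-O-methylmarchantin H
Product: 23 marchantin H
Conditions: BBr3 (6 equiv), CH2Cl2, −78 °C → rt; then H2O, under argon
Reagents that add atoms: none
Why: Lewis acid-mediated cleavage of the three aryl methyl ethers: boron coordinates the ether oxygen and bromide attacks the methyl carbon. The diaryl ethers have no alkyl carbon to attack and persist; work-up under argon limits oxidation of the catechol.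

## Compound list

1 | isovanillin (3-hydroxy-4-methoxybenzaldehyde) | COc1ccc(C=O)cc1O | starting material
2 | methyl 4-fluorobenzoate | COC(=O)c1ccc(F)cc1 | starting material
3 | methyl 4-(5-formyl-2-methoxyphenoxy)benzoate | COC(=O)c1ccc(Oc2cc(C=O)ccc2OC)cc1 | intermediate
4 | methyl 4-[5-(hydroxymethyl)-2-methoxyphenoxy]benzoate | COC(=O)c1ccc(Oc2cc(CO)ccc2OC)cc1 | intermediate
5 | {4-methoxy-3-[4-(methoxycarbonyl)phenoxy]benzyl}triphenylphosphonium bromide | COC(=O)c1ccc(Oc2cc(C[P+](c3ccccc3)(c3ccccc3)c3ccccc3)ccc2OC)cc1.[Br-] | intermediate
6 | 2-hydroxy-3,4-dimethoxybenzaldehyde | COc1ccc(C=O)c(O)c1OC | starting material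
7 | 2-(3-bromophenyl)-1,3-dioxolane | Brc1cccc(c1)C1OCCO1 | starting material
8 | 2-[3-(1,3-dioxolan-2-yl)phenoxy]-3,4-dimethoxybenzaldehyde | COc1ccc(C=O)c(Oc2cccc(c2)C2OCCO2)c1OC | intermediate
9 | {2-[3-(1,3-dioxolan-2-yl)phenoxy]-3,4-dimethoxyphenyl}methanol | COc1ccc(CO)c(Oc2cccc(c2)C2OCCO2)c1OC | intermediate (not isolated)
10 | 3-[6-(hydroxymethyl)-2,3-dimethoxyphenoxy]benzaldehyde | COc1ccc(CO)c(Oc2cccc(C=O)c2)c1OC | intermediate
11 | methyl 4-{2-methoxy-5-[(triphenylphosphoranylidene)methyl]phenoxy}benzoate (ylide) | COC(=O)c1ccc(Oc2cc(C=P(c3ccccc3)(c3ccccc3)c3ccccc3)ccc2OC)cc1 | intermediate (not isolated)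
12 | methyl 4-[5-(2-{3-[6-(hydroxymethyl)-2,3-dimethoxyphenoxy]phenyl}ethenyl)-2-methoxyphenoxy]benzoate, E/Z mixture (geometry left open) | COC(=O)c1ccc(Oc2cc(C=Cc3cccc(Oc4c(CO)ccc(OC)c4OC)c3)ccc2OC)cc1 | intermediate
13 | methyl 4-[5-(2-{3-[6-(hydroxymethyl)-2,3-dimethoxyphenoxy]phenyl}ethyl)-2-methoxyphenoxy]benzoate | COC(=O)c1ccc(Oc2cc(CCc3cccc(Oc4c(CO)ccc(OC)c4OC)c3)ccc2OC)cc1 | intermediate
14 | {4-[5-(2-{3-[6-(hydroxymethyl)-2,3-dimethoxyphenoxy]phenyl}ethyl)-2-methoxyphenoxy]phenyl}methanol | OCc1ccc(Oc2cc(CCc3cccc(Oc4c(CO)ccc(OC)c4OC)c3)ccc2OC)cc1 | intermediate
15 | 1-(bromomethyl)-2-[3-(2-{3-[4-(bromomethyl)phenoxy]-4-methoxyphenyl}ethyl)phenoxy]-3,4-dimethoxybenzene | BrCc1ccc(Oc2cc(CCc3cccc(Oc4c(CBr)ccc(OC)c4OC)c3)ccc2OC)cc1 | intermediate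
16 | 19-membered macrocyclic sulfide, tri-O-methyl (CH2–S–CH2 between ring B and ring C) | COc1ccc2cc1Oc1ccc(cc1)CSCc1ccc(OC)c(OC)c1Oc1cccc(c1)CC2 | intermediate
17 | macrocyclic sulfoxide, tri-O-methyl (racemic at sulfur) | COc1ccc2cc1Oc1ccc(cc1)CS(=O)Cc1ccc(OC)c(OC)c1Oc1cccc(c1)CC2 | intermediate (not isolated)
18 | 19-membered macrocyclic dibenzylic sulfone, tri-O-methyl | COc1ccc2cc1Oc1ccc(cc1)CS(=O)(=O)Cc1ccc(OC)c(OC)c1Oc1cccc(c1)CC2 | intermediate
19 | macrocyclic alpha-bromo sulfone (racemic; bromine drawn on the ring B benzylic carbon) | COc1ccc2cc1Oc1ccc(cc1)C(Br)S(=O)(=O)Cc1ccc(OC)c(OC)c1Oc1cccc(c1)CC2 | intermediate (not isolated)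
20 | macrocyclic trans-2,3-diaryl episulfone (racemic; one enantiomer drawn) | COc1ccc2cc1Oc1ccc(cc1)[C@H]1[C@@H](S1(=O)=O)c1ccc(OC)c(OC)c1Oc1cccc(c1)CC2 | intermediate (not isolated)
21 | 18-membered macrocyclic E-stilbene, tri-O-methyl | COc1ccc2cc1Oc1ccc(cc1)/C=C/c1ccc(OC)c(OC)c1Oc1cccc(c1)CC2 | intermediate
22 | tri-O-methylmarchantin H | COc1ccc2cc1Oc1ccc(cc1)CCc1ccc(OC)c(OC)c1Oc1cccc(c1)CC2 | intermediate
23 | marchantin H | Oc1ccc2cc1Oc1ccc(cc1)CCc1ccc(O)c(O)c1Oc1cccc(c1)CC2 | target

## Step count and least certain steps

Total: 14 steps. Longest linear sequence: 12 steps (1 → 3 → 4 → 5 → 12 → 13 → 14 → 15 → 16 → 18 → 21 → 22 → 23); the branch from 6 and 7 joins at step 6 after two steps.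

Step 12 (key step). The second deprotonation and the 1,3-elimination may be slow if the macrocycle resists bringing the two benzylic carbons into the required geometry. Further halogenation of the α-bromo sulfone would then compete and lead to bromoalkenes or ring-opened sulfonates. CBr2F2 is also volatile and regulated; 1,2-dibromotetrachloroethane is a known substitute bromine source, but that is only a change of conditions. Fallback: set out from 16 and extrude sulfur photochemically (hν 254 nm, P(OMe)3, degassed). Benzylic C–S homolysis, capture of sulfur by the phosphite and recombination of the two benzylic radicals give the CH2CH2 bridge directly. This is a known way from thia-cyclophanes to cyclophanes; it comes back to the route at 22 and step 13 is not needed. This fallback makes no new compound (F0).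

Step 10. Intermolecular S-alkylation may outrun ring closure and give oligomers, and the ring C benzylic bromide may solvolyse or self-alkylate before sulfide reaches it. Fallback: set out from 14 and oxidise both benzylic alcohols (MnO2, CH2Cl2, rt) to the dialdehyde 2-[3-(2-{3-(4-formylphenoxy)-4-methoxyphenyl}ethyl)phenoxy]-3,4-dimethoxybenzaldehyde F1. An intramolecular McMurry coupling (TiCl4, Zn, pyridine, THF, reflux, slow addition; low-valent titanium) then joins the two carbonyl carbons, a ring closure well known for macrocyclic bis(bibenzyl)s. It comes back to the route at 21 (either alkene isomer) and bypasses steps 9 to 12.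

Step 4. The coupling may stall because the phenoxide of 6 is hindered on both sides and chelates copper through the ortho aldehyde; debromination of 7 and slow degradation of the aldehyde on long heating would then dominate. Fallback with reversed polarity: set out from 7 and hydroxylate it (KOH, Pd2(dba)3, tBuXPhos, dioxane–H2O, 100 °C) to 3-(1,3-dioxolan-2-yl)phenol F2. Its phenoxide then displaces fluoride from commercial 2-fluoro-3,4-dimethoxybenzaldehyde (K2CO3, DMF, 120 °C; addition–elimination activated by the ortho aldehyde). It comes back to the route at 8.

Step 7. Hydrogenolysis of the benzylic C–O bond on ring C may accompany saturation of the alkene, because that position is activated by a para methoxy group. Fallback: set out from 12 and reduce the alkene without a metal surface, by diimide generated from p-toluenesulfonyl hydrazide and NaOAc in refluxing DME–H2O. Concerted transfer of H2 to the C=C bond cannot cleave C–O bonds. It comes back to the route at 13 and makes no new compound (F0).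

## Further compounds

F0 | step 12 | none | none
F1 | step 10 | 2-[3-(2-{3-(4-formylphenoxy)-4-methoxyphenyl}ethyl)phenoxy]-3,4-dimethoxybenzaldehyde | O=Cc1ccc(Oc2cc(CCc3cccc(Oc4c(C=O)ccc(OC)c4OC)c3)ccc2OC)cc1
F2 | step 4 | 3-(1,3-dioxolan-2-yl)phenol | Oc1cccc(c1)C1OCCO1
F0 | step 7 | none | none
A1 | alternative 1 | 6-[2-(3-bromo-4-methoxyphenyl)ethyl]-4-(6-formyl-2,3-dimethoxyphenoxy)-2H-pyran-2-one | O=c1cc(Oc2c(C=O)ccc(OC)c2OC)cc(CCc2ccc(OC)c(Br)c2)o1
A2 | alternative 1 | phenyl vinyl sulfone | C=CS(=O)(=O)c1ccccc1
A3 | alternative 1 | 2-{3-[2-(3-bromo-4-methoxyphenyl)ethyl]phenoxy}-3,4-dimethoxybenzaldehyde | O=Cc1ccc(OC)c(OC)c1Oc1cccc(c1)CCc1ccc(OC)c(Br)c1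
A4 | alternative 2 | 2,6-dibromo-4-{2-[3-(6-{2-(3,5-dichloro-4-hydroxyphenyl)ethyl}-2,3-dimethoxyphenoxy)phenyl]ethyl}phenol (seco bisphenol) | Oc1c(Br)cc(cc1Br)CCc1cccc(c1)Oc1c(CCc2cc(Cl)c(O)c(Cl)c2)ccc(OC)c1OC
A5 | alternative 2 | trihalogenated macrocycle with ring C as its dimethyl ether | Oc1c(Br)cc2cc1Oc1c(Cl)cc(cc1Cl)CCc1ccc(OC)c(OC)c1Oc1cccc(c1)CC2
A6 | alternative 3 | 1-(2-fluoro-3,4-dimethoxyphenyl)-2-[4-(5-{2-(3-hydroxyphenyl)ethyl}-2-methoxyphenoxy)phenyl]ethan-1-one (seco fluoro ketone) | COc1ccc(CCc2cccc(O)c2)cc1Oc1ccc(CC(=O)c2ccc(OC)c(OC)c2F)cc1
A7 | alternative 3 | macrocyclic ketone at the ring B–ring C bridge, tri-O-methyl | COc1ccc2cc1Oc1ccc(cc1)CC(=O)c1ccc(OC)c(OC)c1Oc1cccc(c1)CC2
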